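**Plan**
1. With the 7-OH masked as a benzyl ether and the 4'-OMe taken back to a phenol, ring B is cut at C1'-C6' and C2'-C3'. This is possible because ring B is a para-disubstituted benzene that carries only C2 of ring C (at C1') and one oxygen (at C4'), while C2', C3', C5' and C6' are plain CH. The pieces are a 2-ethynylchromone and a 1-methoxy-3-silyloxybutadiene.
2. Further cuts: C2-C(sp) (cross-coupling on a 2-iodochromone), O1-C2 and C2-C3 of ring C (one-carbon insertion into an ortho-hydroxy omega-methoxyacetophenone), and C4-C4a (aryl-metal acylation).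
3. Ring A comes from symmetrical 1,2,4,5-tetramethoxybenzene. One CH becomes the 7-oxygen, the opposite CH takes the acyl group, and one of two equivalent ortho methyl ethers is removed to free O1.
4. Forward order: ring A is fully substituted, ring C is closed, the alkyne is attached, ring B is built, then 4'-O-methylation and 7-O-debenzylation follow.
5. The target has no stereocentre and no stereogenic double bond. The single sp3 centre of the cycloadduct forms racemic and disappears on aromatization.

Key step: step 12

Remark: 23 is drawn without configuration (racemic, stereocentre lost in the same flask) and 15 without double-bond geometry (both isomers cyclize). Compound 10 and TMPZnCl·LiCl in THF (TMP = 2,2,6,6-tetramethylpiperidin-1-yl) are taken as purchasable.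

**Step 1**
Reactants: 1 2,4,5-trimethoxybenzaldehyde
Product: 3 2,4,5-trimethoxyphenol, via aryl formate 2 (not isolated)
Conditions: mCPBA, CH2Cl2, 0 °C to rt; then K2CO3 (cat.), MeOH, rt, under N2
Reagents that add atoms: mCPBA (3-chloroperoxybenzoic acid), O=C(OO)c1cccc(Cl)c1
Why: Baeyer-Villiger oxidation of an electron-rich benzaldehyde goes with aryl migration to formate 2, which mild methanolysis converts into the phenol.

**Step 2**
Reactants: 3 2,4,5-trimethoxyphenol
Product: 4 1,2,4,5-tetramethoxybenzene
Conditions: MeI, K2CO3, acetone, reflux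
Reagents that add atoms: iodomethane, CI
Why: Williamson ether synthesis on an unhindered phenoxide gives the symmetrical tetraether, in which the two remaining ring CH positions are equivalent.

**Step 3**
Reactants: 4 1,2,4,5-tetramethoxybenzene
Product: 7 2,3,5,6-tetramethoxyphenol, via aryllithium 5 (not isolated), via dimethyl arylboronate 6 (not isolated)
Conditions: n-BuLi (1.05 equiv), THF, 0 °C to rt; B(OMe)3, −78 °C to rt; AcOH, 30% H2O2, 0 °C to rt
Reagents that add atoms: hydrogen peroxide, OO (oxygen of 7); n-butyllithium, [Li]CCCC (lithium of 5 only); trimethyl borate, COB(OC)OC (boron of 6 only)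
Why: Directed ortho-metalation removes the proton lying between two methoxy groups (either one, by symmetry), and borylation-oxidation turns C-Li into C-OH under non-basic conditions that spare the oxidation-prone phenol.

**Step 4**
Reactants: 7 2,3,5,6-tetramethoxyphenol
Product: 8 3-(benzyloxy)-1,2,4,5-tetramethoxybenzene
Conditions: BnBr, K2CO3, DMF, rt
Reagents that add atoms: benzyl bromide, BrCc1ccccc1
Why: Williamson ether synthesis masks the future 7-OH as the only ether in the molecule that hydrogenolysis can later remove.

**Step 5**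
Reactants: 8 3-(benzyloxy)-1,2,4,5-tetramethoxybenzene
Product: 9 1-(benzyloxy)-4-bromo-2,3,5,6-tetramethoxybenzene
Conditions: NBS (1.05 equiv), MeCN, 0 °C to rt, dark
Reagents that add atoms: N-bromosuccinimide, O=C1CCC(=O)N1Br
Why: Electrophilic aromatic bromination finds a single free position on the pentaalkoxy ring, which is far more nucleophilic than the benzyl phenyl ring, and a polar solvent in the dark suppresses radical attack at the benzylic CH2.

**Step 6**
Reactants: 9 1-(benzyloxy)-4-bromo-2,3,5,6-tetramethoxybenzene; 10 N,2-dimethoxy-N-methylacetamide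
Product: 12 1-[4-(benzyloxy)-2,3,5,6-tetramethoxyphenyl]-2-methoxyethan-1-one, via aryllithium 11 (not isolated)
Conditions: n-BuLi, THF, −78 °C; 10, −78 to 0 °C; then 1 M HCl
Reagents that add atoms: n-butyllithium, [Li]CCCC (lithium of 11 only)
Why: Bromine-lithium exchange at −78 °C outruns deprotonation of the benzylic CH2, and the Weinreb ketone synthesis stops at the ketone because the chelated tetrahedral adduct survives until the acid quench.

**Step 7**
Reactants: 12 1-[4-(benzyloxy)-2,3,5,6-tetramethoxyphenyl]-2-methoxyethan-1-one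
Product: 14 1-[4-(benzyloxy)-2-hydroxy-3,5,6-trimethoxyphenyl]-2-methoxyethan-1-one, via dichloroboron chelate 13 (not isolated)
Conditions: BCl3 (1.1 equiv), CH2Cl2, −78 to −20 °C; then H2O
Reagents that add atoms: boron trichloride, ClB(Cl)Cl (boron and chlorine of 13 only)
Why: In this chelation-directed aryl methyl ether cleavage BCl3 binds the ketone oxygen and one of the two equivalent ortho methoxy groups, chloride removes that methyl group, and the six-membered chelate 13 shields the second ortho ether while the limited reagent charge and low temperature should spare the benzyl ether.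

**Step 8**
Reactants: 14 1-[4-(benzyloxy)-2-hydroxy-3,5,6-trimethoxyphenyl]-2-methoxyethan-1-one
Product: 16 7-(benzyloxy)-3,5,6,8-tetramethoxy-4H-chromen-4-one, via enaminone 15 (not isolated)
Conditions: Me2NCH(OMe)2, toluene, 100 °C; then AcOH, 80 °C
Reagents that add atoms: N,N-dimethylformamide dimethyl acetal, COC(OC)N(C)C
Why: Condensation of the ketone CH2 with the amide acetal gives enaminone 15, and the ortho phenol closes ring C by conjugate addition-elimination of dimethylamine, the standard enaminone route to 3-substituted chromones.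

**Step 9**
Reactants: 16 7-(benzyloxy)-3,5,6,8-tetramethoxy-4H-chromen-4-one
Product: 18 7-(benzyloxy)-2-iodo-3,5,6,8-tetramethoxy-4H-chromen-4-one, via chromon-2-ylzinc chloride 17 (not isolated)
Conditions: TMPZnCl·LiCl (1.3 equiv), THF, 25 °C; then I2, THF, 0 °C
Reagents that add atoms: iodine, II; TMPZnCl·LiCl, CC1(C)CCCC(C)(C)N1[Zn]Cl.[Li+].[Cl-] (zinc and chlorine of 17 only)
Why: Directed metalation with a hindered zinc amide removes the only vinylic proton, C2-H, which is acidified by O1 and flanked by the coordinating 3-methoxy group, without adding to the carbonyl group, and iodolysis of the C-Zn bond gives the iodide.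

**Step 10**
Reactants: 18 7-(benzyloxy)-2-iodo-3,5,6,8-tetramethoxy-4H-chromen-4-one; 19 trimethylsilylacetylene
Product: 20 7-(benzyloxy)-3,5,6,8-tetramethoxy-2-[(trimethylsilyl)ethynyl]-4H-chromen-4-one
Conditions: PdCl2(PPh3)2 (3 mol%), CuI (5 mol%), Et3N, THF, rt
Reagents that add atoms: none
Why: In this Sonogashira coupling the C2-I bond of a beta-iodo enone adds readily to zerovalent palladium at room temperature, and a tertiary amine base avoids addition-elimination at C2.

**Step 11**
Reactants: 20 7-(benzyloxy)-3,5,6,8-tetramethoxy-2-[(trimethylsilyl)ethynyl]-4H-chromen-4-one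
Product: 21 7-(benzyloxy)-2-ethynyl-3,5,6,8-tetramethoxy-4H-chromen-4-one
Conditions: Bu4NF (1.1 equiv), AcOH (1.2 equiv), THF, 0 °C
Reagents that add atoms: none
Why: Fluoride-induced protodesilylation of the alkynylsilane is buffered with acetic acid so that no alkoxide or hydroxide can add to the acceptor alkyne or open the pyranone.

**Step 12**
Reactants: 21 7-(benzyloxy)-2-ethynyl-3,5,6,8-tetramethoxy-4H-chromen-4-one; 22 trans-1-methoxy-3-(trimethylsilyloxy)-1,3-butadiene
Product: 24 7-(benzyloxy)-2-(4-hydroxyphenyl)-3,5,6,8-tetramethoxy-4H-chromen-4-one, via cyclohexadiene adduct 23 (not isolated)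
Conditions: 22 (4 equiv, in portions), toluene, sealed tube, 130 °C; then 1 M HCl, THF, rt
Reagents that add atoms: none
Why: Proposed new method: the ethynyl group of 21 is linked through C2=C3 to the C4 carbonyl and should behave as a vinylogous ynone with its largest LUMO coefficient on the terminal carbon, so a concerted but asynchronous (4+2) cycloaddition with the electron-rich diene 22 forms C2'-C3' ahead of C1'-C6' and gives the 1,4-cyclohexadiene 23. The closest known reaction type is the Diels-Alder aromatization of 1-alkoxy-3-silyloxybutadienes with propiolates and ethynyl ketones, which delivers para-hydroxyaryl carbonyl compounds; a chromon-2-yl group as the sole activator of the alkyne is the untested element, hence the excess diene and the high temperature. Ring B closes by intermolecular (4+2) annulation, with four ring carbons from 22 and two from the alkyne. The one stereocentre of 23 (C6', racemic) needs no control, because dilute acid expels methanol and hydrolyses the silyl enol ether, and the resulting dienone tautomerizes to phenol 24. The step needs para regiochemistry, which is secured by pairing the CH2 terminus of 22 (largest HOMO coefficient) with the unsubstituted alkyne carbon, a match that polarity and sterics both favour. It also needs chemoselectivity for the alkyne, which is secured by the tetrasubstituted, donor-laden C2=C3 bond and by the absence of any Lewis acid that could switch on hetero-Diels-Alder addition at C4=O.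

**Step 13**
Reactants: 24 7-(benzyloxy)-2-(4-hydroxyphenyl)-3,5,6,8-tetramethoxy-4H-chromen-4-one
Product: 25 7-(benzyloxy)-3,5,6,8-tetramethoxy-2-(4-methoxyphenyl)-4H-chromen-4-one
Conditions: MeI, K2CO3, acetone, reflux
Reagents that add atoms: iodomethane, CI
Why: Williamson ether synthesis acts on the only free hydroxyl group of the molecule, the unhindered 4'-phenol.

**Step 14**
Reactants: 25 7-(benzyloxy)-3,5,6,8-tetramethoxy-2-(4-methoxyphenyl)-4H-chromen-4-one
Product: 26 7-hydroxy-3,5,6,8-tetramethoxy-2-(4-methoxyphenyl)-4H-chromen-4-one (target)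
Conditions: H2 (1 atm), 10% Pd/C, EtOAc/MeOH, rt
Reagents that add atoms: none
Why: Catalytic hydrogenolysis cleaves the aryl benzyl ether and leaves the five methyl ethers and the aromatic pyranone C2=C3 bond untouched, which frees the 7-OH.

**Compound list**
1 | 2,4,5-trimethoxybenzaldehyde | COc1cc(OC)c(C=O)cc1OC | starting material
2 | 2,4,5-trimethoxyphenyl formate (not isolated) | COc1cc(OC)c(OC=O)cc1OC | intermediate
3 | 2,4,5-trimethoxyphenol | COc1cc(OC)c(O)cc1OC | intermediate
4 | 1,2,4,5-tetramethoxybenzene | COc1cc(OC)c(OC)cc1OC | intermediate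
5 | 2,3,5,6-tetramethoxyphenyllithium (not isolated) | [Li]c1c(OC)c(OC)cc(OC)c1OC | intermediate
6 | dimethyl (2,3,5,6-tetramethoxyphenyl)boronate (not isolated) | COB(OC)c1c(OC)c(OC)cc(OC)c1OC | intermediate
7 | 2,3,5,6-tetramethoxyphenol | Oc1c(OC)c(OC)cc(OC)c1OC | intermediate
8 | 3-(benzyloxy)-1,2,4,5-tetramethoxybenzene | COc1cc(OC)c(OC)c(OCc2ccccc2)c1OC | intermediate
9 | 1-(benzyloxy)-4-bromo-2,3,5,6-tetramethoxybenzene | COc1c(Br)c(OC)c(OC)c(OCc2ccccc2)c1OC | intermediate
10 | N,2-dimethoxy-N-methylacetamide | COCC(=O)N(C)OC | starting material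
11 | 4-(benzyloxy)-2,3,5,6-tetramethoxyphenyllithium (not isolated) | [Li]c1c(OC)c(OC)c(OCc2ccccc2)c(OC)c1OC | intermediate
12 | 1-[4-(benzyloxy)-2,3,5,6-tetramethoxyphenyl]-2-methoxyethan-1-one | COCC(=O)c1c(OC)c(OC)c(OCc2ccccc2)c(OC)c1OC | intermediate
13 | dichloroboron chelate of 14, aryl-O-BCl2 held by the ketone oxygen (not isolated) | COCC(=O)c1c(OB(Cl)Cl)c(OC)c(OCc2ccccc2)c(OC)c1OC | intermediate
14 | 1-[4-(benzyloxy)-2-hydroxy-3,5,6-trimethoxyphenyl]-2-methoxyethan-1-one | COCC(=O)c1c(O)c(OC)c(OCc2ccccc2)c(OC)c1OC | intermediate
15 | 1-[4-(benzyloxy)-2-hydroxy-3,5,6-trimethoxyphenyl]-3-(dimethylamino)-2-methoxyprop-2-en-1-one, geometry open (not isolated) | COC(=CN(C)C)C(=O)c1c(O)c(OC)c(OCc2ccccc2)c(OC)c1OC | intermediate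
16 | 7-(benzyloxy)-3,5,6,8-tetramethoxy-4H-chromen-4-one | COc1coc2c(OC)c(OCc3ccccc3)c(OC)c(OC)c2c1=O | intermediate
17 | [7-(benzyloxy)-3,5,6,8-tetramethoxy-4-oxo-4H-chromen-2-yl]zinc chloride (not isolated) | COc1c([Zn]Cl)oc2c(OC)c(OCc3ccccc3)c(OC)c(OC)c2c1=O | intermediate
18 | 7-(benzyloxy)-2-iodo-3,5,6,8-tetramethoxy-4H-chromen-4-one | COc1c(I)oc2c(OC)c(OCc3ccccc3)c(OC)c(OC)c2c1=O | intermediate
19 | trimethylsilylacetylene | C#C[Si](C)(C)C | starting material
20 | 7-(benzyloxy)-3,5,6,8-tetramethoxy-2-[(trimethylsilyl)ethynyl]-4H-chromen-4-one | COc1c(C#C[Si](C)(C)C)oc2c(OC)c(OCc3ccccc3)c(OC)c(OC)c2c1=O | intermediate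
21 | 7-(benzyloxy)-2-ethynyl-3,5,6,8-tetramethoxy-4H-chromen-4-one | C#Cc1oc2c(OC)c(OCc3ccccc3)c(OC)c(OC)c2c(=O)c1OC | intermediate
22 | trans-1-methoxy-3-(trimethylsilyloxy)-1,3-butadiene | CO/C=C/C(=C)O[Si](C)(C)C | starting material
23 | 7-(benzyloxy)-3,5,6,8-tetramethoxy-2-[6-methoxy-4-(trimethylsilyloxy)cyclohexa-1,4-dien-1-yl]-4H-chromen-4-one, racemic (not isolated) | COC1C=C(O[Si](C)(C)C)CC=C1c1oc2c(OC)c(OCc3ccccc3)c(OC)c(OC)c2c(=O)c1OC | intermediate
24 | 7-(benzyloxy)-2-(4-hydroxyphenyl)-3,5,6,8-tetramethoxy-4H-chromen-4-one | COc1c(-c2ccc(O)cc2)oc2c(OC)c(OCc3ccccc3)c(OC)c(OC)c2c1=O | intermediate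
25 | 7-(benzyloxy)-3,5,6,8-tetramethoxy-2-(4-methoxyphenyl)-4H-chromen-4-one | COc1ccc(-c2oc3c(OC)c(OCc4ccccc4)c(OC)c(OC)c3c(=O)c2OC)cc1 | intermediate
26 | 7-hydroxy-3,5,6,8-tetramethoxy-2-(4-methoxyphenyl)-4H-chromen-4-one (CNP0495887.0) | COc1ccc(-c2oc3c(OC)c(O)c(OC)c(OC)c3c(=O)c2OC)cc1 | target

**Step count and risks**

Total step count: 14. Longest linear sequence: 14 steps, from 1 to 26; compounds 10, 19 and 22 are bought and enter directly.

**Step 12.** The alkyne is activated only through a donor-substituted pyranone. The cycloaddition may therefore be slower than thermal decay of the diene and oligomerization of the alkyne. The fallback uses known chemistry and brings ring B in preformed instead of building it. It sets out from iodide 18. A Suzuki-Miyaura coupling with commercial 4-methoxyphenylboronic acid (Pd(PPh3)4, K2CO3, dioxane/H2O, 80 °C) forms C2-C1' directly and comes back to the route at 25, so that steps 10 to 13 drop out. No compound outside the list is made (F0).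

**Step 7.** The benzyl ether, flanked by two coordinating methoxy groups, may be lost together with the ortho methyl group, or cleavage may stall at partial conversion. The fallback gives up selectivity in the cleavage and regains it in the protection. It sets out from 12. Excess BCl3 (3 equiv, CH2Cl2, 0 °C) strips both the benzyl group and one ortho methyl group to give 1-(2,4-dihydroxy-3,5,6-trimethoxyphenyl)-2-methoxyethan-1-one F1. One equivalent of BnBr with K2CO3 in acetone then alkylates only the 4-OH, because the 2-OH is tied up in a hydrogen bond to the ketone. This comes back to the route at 14.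

**Step 9.** Metalation may be incomplete on this electron-rich chromone, or the beta-iodo enone may decompose during isolation. The fallback builds the C2 carbon in with ring C and needs no C2-H functionalization. It sets out from 14.
- Kostanecki-Robinson acylation-cyclization (Ac2O, NaOAc, 170 °C) gives 7-(benzyloxy)-3,5,6,8-tetramethoxy-2-methyl-4H-chromen-4-one F2.
- Riley oxidation of the vinylogously activated methyl group (SeO2, dioxane, reflux) gives 7-(benzyloxy)-3,5,6,8-tetramethoxy-4-oxo-4H-chromene-2-carbaldehyde F3.
- Seyferth-Gilbert homologation with dimethyl (1-diazo-2-oxopropyl)phosphonate (K2CO3, MeOH, 0 °C) gives the terminal alkyne and comes back to the route at 21, replacing steps 8 to 11.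

**Further compounds**
F0 | step 12 | none | none
F1 | step 7 | 1-(2,4-dihydroxy-3,5,6-trimethoxyphenyl)-2-methoxyethan-1-one | COCC(=O)c1c(O)c(OC)c(O)c(OC)c1OC
F2 | step 9 | 7-(benzyloxy)-3,5,6,8-tetramethoxy-2-methyl-4H-chromen-4-one | COc1c(C)oc2c(OC)c(OCc3ccccc3)c(OC)c(OC)c2c1=O
F3 | step 9 | 7-(benzyloxy)-3,5,6,8-tetramethoxy-4-oxo-4H-chromene-2-carbaldehyde | COc1c(C=O)oc2c(OC)c(OCc3ccccc3)c(OC)c(OC)c2c1=O
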